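**Plan**

1. Numbering: lactone C1(=O), O2, C3, C4; benzo ring A C4a–C8a; side chain C1′–C15′. Retrosynthetic cuts, in order: O–CH3 of the C8 phenol ether; C2′–C3′ (alkyl–alkyl coupling of a 3-vinyl lactone with a (Z)-C13 bromide); the lactone bond O2–C3; C3–C4 (benzylic alkylation); C5′–C6′ in the chain piece (acetylide alkylation).
2. Enabling feature: C3 is a secondary C–O carbon flanked by benzylic C4 and the plain methylenes C1′/C2′. With C1′=C2′ written as a vinyl group, C3 becomes the substituted end of an allyl unit lying 6-exo to the carboxyl oxygen on C1 across C8a–C4a–C4 of ring A. This allyl unit is the redox isomer of a terminal but-3-ynyl arm.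
3. Forward: ring A is bought as 2-methoxy-6-methylbenzoic acid and propargylated at its methyl group; lactone ring B then closes at O2–C3 by rhodium-catalysed cycloisomerisation of the alkynoic acid. The vinyl helper is used up by hydroboration and Suzuki–Miyaura coupling, which joins C3′–C15′; demethylation ends the route.
4. Stereochemistry: C3 is set in the ring closure by the chiral diphosphine on rhodium. The 6′Z alkene comes from syn semihydrogenation of an alkyne in the chain fragment and is carried through untouched.

Key step: step 2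

Remark: the sense of induction of (R,R)-DIOP in this ring closure is assumed to give the 3S vinyl lactone; if the opposite sense is found, (S,S)-DIOP is used instead.

**Route**

Step 1
Reactants: 1 2-methoxy-6-methylbenzoic acid; 2 3-bromo-1-(trimethylsilyl)prop-1-yne
Product: 4 2-(but-3-yn-1-yl)-6-methoxybenzoic acid, via C-silyl alkynyl acid 3 (not isolated)
Conditions: LiN(iPr)2 (2.3 equiv), THF, −78 → 0 °C; 2, −78 °C → rt; then MeOH, K2CO3 (0.2 equiv), rt; 1 M HCl
Reagents that add atoms: none
Why: Lateral lithiation of the o-toluic acid gives the dilithio carboxylate–benzyl anion, whose SN2 alkylation by the propargylic bromide forms the C4–C3 bond (the silyl cap prevents acetylide formation and disfavours SN2′ attack), and base-catalysed methanolysis of the C(sp)–Si bond then frees the terminal alkyne; no stereocenter is formed.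

Step 2
Reactants: 4 2-(but-3-yn-1-yl)-6-methoxybenzoic acid
Product: 6 (3S)-3-ethenyl-8-methoxy-3,4-dihydro-1H-isochromen-1-one, via allenyl acid 5 (not isolated)
Conditions: [Rh(cod)Cl]2 (2.5 mol %), (R,R)-DIOP (6 mol %), ClCH2CH2Cl (0.05 M), 70 °C
Reagents that add atoms: none
Why: The carboxylic acid adds oxidatively to the monovalent rhodium–diphosphine complex to give a trivalent rhodium hydride carboxylate; hydrometalation of the terminal alkyne and β-hydride elimination isomerise the but-3-ynyl arm to the allene 5, and re-insertion of the allene gives a π-allyl rhodium carboxylate spanning C3–C1′–C2′, whose C–O reductive elimination at C3 forms the O2–C3 bond and returns monovalent rhodium. The closest known reaction type is the rhodium/DIOP-catalysed redox-neutral addition of carboxylic acids to terminal alkynes and allenes, which gives branched allylic esters and, intramolecularly, vinyl lactones. Ring B closes in the 6-exo-trig mode, the carboxyl oxygen attacking the substituted allyl terminus with the vinyl group left outside the ring. The new stereocenter C3 is set under catalyst control by the C2-symmetric diphosphine, which differentiates the two faces of the allyl terminus in the C–O bond-forming step; nothing else in the substrate is stereogenic. The step needs branched over linear attack, isomerisation over direct addition of the acid across the triple bond, and ring closure over β-hydride loss to a conjugated diene; attack at C2′ would need an eight-membered ring and direct addition a seven- or eight-membered enol lactone, whereas the benzo tether holds the carboxylate within reach of C3 only, and the methyl ether keeps the phenol out of play.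

Step 3
Reactants: 7 dec-1-yne; 8 1,3-dibromopropane
Product: 9 1-bromotridec-4-yne
Conditions: n-BuLi (1.0 equiv), THF, −78 → 0 °C; then 8 (3 equiv), DMPU, −20 °C → rt
Reagents that add atoms: none
Why: SN2 alkylation of the lithium acetylide, with the dibromide in excess so that mono-substitution should dominate; no stereocenter is formed.

Step 4
Reactants: 9 1-bromotridec-4-yne
Product: 10 (4Z)-1-bromotridec-4-ene
Conditions: H2 (1 atm), Pd/CaCO3 poisoned with Pb(OAc)2 (Lindlar catalyst), quinoline, hexane, rt
Reagents that add atoms: none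
Why: Lindlar semihydrogenation: syn delivery of H2 on the lead-poisoned palladium surface should stop at the alkene and fixes the 4Z (later 6′Z) geometry, the primary bromide being inert.

Step 5
Reactants: 6 (3S)-3-ethenyl-8-methoxy-3,4-dihydro-1H-isochromen-1-one; 11 9-borabicyclo[3.3.1]nonane; 10 (4Z)-1-bromotridec-4-ene
Product: 13 (3R)-8-methoxy-3-[(6Z)-pentadec-6-en-1-yl]-3,4-dihydro-1H-isochromen-1-one, via B-alkyl-9-BBN 12 (not isolated)
Conditions: 11 (0.5 M in THF, 0.95 equiv per 6), THF, 0 °C → rt; then 10 (0.8 equiv per 6), Pd(OAc)2 (4 mol %), PCy3 (8 mol %), K3PO4·H2O (1.3 equiv), THF, rt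
Reagents that add atoms: none
Why: Anti-Markovnikov hydroboration puts boron on the terminal carbon C2′, and a B-alkyl Suzuki–Miyaura alkyl–alkyl coupling with the electron-rich Pd/PCy3 catalyst (fast oxidative addition of the primary bromide, β-hydride elimination held back) forms C2′–C3′; the borane is used in deficit so that none is left to touch the Z-alkene of 10, and C3 is not involved (the descriptor changes from S to R only because the priorities of C1′ and C4 change).

Step 6
Reactants: 13 (3R)-8-methoxy-3-[(6Z)-pentadec-6-en-1-yl]-3,4-dihydro-1H-isochromen-1-one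
Product: 14 (3R)-8-hydroxy-3-[(6Z)-pentadec-6-en-1-yl]-3,4-dihydro-1H-isochromen-1-one
Conditions: BCl3 (1 M in CH2Cl2, 2.5 equiv), CH2Cl2, −78 → 0 °C; aq. NaHCO3
Reagents that add atoms: none
Why: Lewis-acid ether cleavage: BCl3 chelates the C1 carbonyl and the peri C8 methoxy oxygen and chloride removes the methyl group by SN2, which should leave the lactone, the Z-alkene and C3 unchanged.

**Compound list**

1 | 2-methoxy-6-methylbenzoic acid | COc1cccc(C)c1C(=O)O | starting material
2 | 3-bromo-1-(trimethylsilyl)prop-1-yne | C[Si](C)(C)C#CCBr | starting material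
3 | 2-methoxy-6-[4-(trimethylsilyl)but-3-yn-1-yl]benzoic acid (formed in the flask) | COc1cccc(CCC#C[Si](C)(C)C)c1C(=O)O | intermediate
4 | 2-(but-3-yn-1-yl)-6-methoxybenzoic acid | COc1cccc(CCC#C)c1C(=O)O | intermediate
5 | 2-(buta-2,3-dien-1-yl)-6-methoxybenzoic acid (formed in the flask) | COc1cccc(CC=C=C)c1C(=O)O | intermediate
6 | (3S)-3-ethenyl-8-methoxy-3,4-dihydro-1H-isochromen-1-one | C=C[C@@H]1Cc2cccc(OC)c2C(=O)O1 | intermediate
7 | dec-1-yne | C#CCCCCCCCC | starting material
8 | 1,3-dibromopropane | BrCCCBr | starting material
9 | 1-bromotridec-4-yne | CCCCCCCCC#CCCCBr | intermediate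
10 | (4Z)-1-bromotridec-4-ene | CCCCCCCC/C=C\CCCBr | intermediate
11 | 9-borabicyclo[3.3.1]nonane (9-BBN-H) | B1C2CCCC1CCC2 | starting material
12 | (3R)-3-[2-(9-borabicyclo[3.3.1]nonan-9-yl)ethyl]-8-methoxy-3,4-dihydro-1H-isochromen-1-one (formed in the flask) | B1(CC[C@@H]2Cc3cccc(OC)c3C(=O)O2)C4CCCC1CCC4 | intermediate
13 | (3R)-8-methoxy-3-[(6Z)-pentadec-6-en-1-yl]-3,4-dihydro-1H-isochromen-1-one | CCCCCCCC/C=C\CCCCC[C@@H]1Cc2cccc(OC)c2C(=O)O1 | intermediate
14 | (3R)-8-hydroxy-3-[(6Z)-pentadec-6-en-1-yl]-3,4-dihydro-1H-isochromen-1-one | CCCCCCCC/C=C\CCCCC[C@@H]1Cc2cccc(O)c2C(=O)O1 | target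

**Count**

Total steps: 6. Longest linear sequence: 4 steps (steps 1, 2, 5, 6 from compound 1; equally steps 3, 4, 5, 6 from compound 7).

**Steps most likely to fail**

Step 2. What may go wrong: insufficient enantiofacial discrimination in the C–O bond-forming step at the allyl-rhodium, or diversion of the allyl-rhodium by β-hydride loss at C4 toward a conjugated diene before the ring closes. The fallback sets out from 7 and comes back at 13; it closes the same O2–C3 bond by a stereospecific SN2 inversion, with the stereocenter taken from the chiral pool. The lithium acetylide of 7 (n-BuLi, THF/DMPU) is alkylated with excess 1,4-dibromobutane to 1-bromotetradec-5-yne F1. Magnesium in THF converts it into tetradec-5-yn-1-ylmagnesium bromide F2, which opens (S)-epichlorohydrin at the unsubstituted oxirane carbon (CuI 10 mol %, THF, −40 °C) to (2S)-1-chloroheptadec-8-yn-2-ol F3. NaOH then closes (2S)-2-(pentadec-6-yn-1-yl)oxirane F4. Commercial 2-methoxybenzoic acid is lithiated ortho to the carboxylate (s-BuLi, TMEDA, THF, −78 °C) to lithium 2-lithio-6-methoxybenzoate F5, which opens F4 at its terminal carbon (BF3·OEt2, −78 °C) to 2-[(2S)-2-hydroxyheptadec-8-yn-1-yl]-6-methoxybenzoic acid F6. This acid is worked up at pH 4–5 and kept cold so that it does not lactonise with retention. Mitsunobu lactonisation (PPh3, DIAD, THF, 0 °C) closes O2–C3 with inversion to (3R)-8-methoxy-3-(pentadec-6-yn-1-yl)-3,4-dihydro-1H-isochromen-1-one F7, and Lindlar semihydrogenation under the conditions of step 4 gives 13.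

Step 5. What may go wrong: slow transmetalation of the B-alkyl group, so that the alkylpalladium bromide decays by β-hydride elimination, or hydroboration of the Z-alkene of 10 by borane that has not been consumed. The fallback sets out from 6 and comes back at 13; it reverses the polarity of the two partners. Compound 6 is hydroborated to 12 as in step 5 and oxidised (NaBO3·4H2O, THF/H2O, rt) to (3S)-3-(2-hydroxyethyl)-8-methoxy-3,4-dihydro-1H-isochromen-1-one F8. Iodination (I2, PPh3, imidazole, CH2Cl2, 0 °C) gives (3S)-3-(2-iodoethyl)-8-methoxy-3,4-dihydro-1H-isochromen-1-one F9. Bromide 10 is converted (Zn dust, LiCl, THF, 50 °C) into [(4Z)-tridec-4-en-1-yl]zinc bromide F10. Negishi alkyl–alkyl coupling of F9 with F10 (Pd2(dba)3, tricyclopentylphosphine, N-methylimidazole, THF/NMP, 80 °C) should give 13.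

Step 1. What may go wrong: ring metalation instead of lateral metalation, proton transfer between the dianion and the product leading to double alkylation, or SN2′ attack on the propargylic bromide. The fallback sets out from 1 and comes back at 4; it reverses the polarity at the benzylic carbon. Acid 1 is esterified (MeI, K2CO3, DMF) to methyl 2-methoxy-6-methylbenzoate F11, and Wohl–Ziegler bromination (NBS, AIBN, PhCF3, 80 °C) gives methyl 2-(bromomethyl)-6-methoxybenzoate F12. Commercial 1-(trimethylsilyl)prop-1-yne is lithiated (n-BuLi, TMEDA, THF, −78 → 0 °C) to [3-(trimethylsilyl)prop-2-yn-1-yl]lithium F13, which displaces the benzylic bromide of F12 at −78 °C to give methyl 2-methoxy-6-[4-(trimethylsilyl)but-3-yn-1-yl]benzoate F14. KOH in MeOH/H2O at reflux hydrolyses the ester and cleaves the C–Si bond to give 4.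

**Further compounds**

F1 | step 2 | 1-bromotetradec-5-yne | CCCCCCCCC#CCCCCBr
F2 | step 2 | tetradec-5-yn-1-ylmagnesium bromide | CCCCCCCCC#CCCCC[Mg]Br
F3 | step 2 | (2S)-1-chloroheptadec-8-yn-2-ol | CCCCCCCCC#CCCCCC[C@H](O)CCl
F4 | step 2 | (2S)-2-(pentadec-6-yn-1-yl)oxirane | CCCCCCCCC#CCCCCC[C@H]1CO1
F5 | step 2 | lithium 2-lithio-6-methoxybenzoate | [Li]c1cccc(OC)c1C(=O)O[Li]
F6 | step 2 | 2-[(2S)-2-hydroxyheptadec-8-yn-1-yl]-6-methoxybenzoic acid | CCCCCCCCC#CCCCCC[C@H](O)Cc1cccc(OC)c1C(=O)O
F7 | step 2 | (3R)-8-methoxy-3-(pentadec-6-yn-1-yl)-3,4-dihydro-1H-isochromen-1-one | CCCCCCCCC#CCCCCC[C@@H]1Cc2cccc(OC)c2C(=O)O1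
F8 | step 5 | (3S)-3-(2-hydroxyethyl)-8-methoxy-3,4-dihydro-1H-isochromen-1-one | OCC[C@@H]1Cc2cccc(OC)c2C(=O)O1
F9 | step 5 | (3S)-3-(2-iodoethyl)-8-methoxy-3,4-dihydro-1H-isochromen-1-one | ICC[C@@H]1Cc2cccc(OC)c2C(=O)O1
F10 | step 5 | [(4Z)-tridec-4-en-1-yl]zinc bromide | CCCCCCCC/C=C\CCC[Zn]Br
F11 | step 1 | methyl 2-methoxy-6-methylbenzoate | COc1cccc(C)c1C(=O)OC
F12 | step 1 | methyl 2-(bromomethyl)-6-methoxybenzoate | COc1cccc(CBr)c1C(=O)OC
F13 | step 1 | [3-(trimethylsilyl)prop-2-yn-1-yl]lithium | [Li]CC#C[Si](C)(C)C
F14 | step 1 | methyl 2-methoxy-6-[4-(trimethylsilyl)but-3-yn-1-yl]benzoate | COc1cccc(CCC#C[Si](C)(C)C)c1C(=O)OC
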